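The route rests on cutting the lactone O1–C5 bond together with C6–C7: both are made in one magnesium-directed nitrile oxide (3+2) cycloaddition between a C7–C14 (Z)-alkenyl nitrile oxide and the terminal alkene of a C1–C6 β-hydroxy ester. The step exploits the 1,3-syn pair O3/O5 flanking the C4 methyl and the 1,3 pattern O5/O7 of the lactone side chain: the isoxazoline ring (O–N=C7–C6–C5) is a masked aldol, cut at N–O late, after which the C5 hydroxyl directs the C7 reduction and closes the oxan-2-one ring on C1. One crotylation product supplies all three stereotriads; a B-alkyl Suzuki coupling joins C14–C15.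

Key step: step 23

Remarks: atom numbers C1–C24 follow the target chain (C1 = lactone carbonyl, C24 = terminal diene CH2). TBS = tert-butyldimethylsilyl. Oxime 18 is used as its C=N isomer mixture, since both isomers give the same nitrile oxide.

**Common stereotriad**

Step 1
Reactants: 1 methyl (S)-3-hydroxy-2-methylpropanoate
Product: 2 methyl (S)-3-(TBS-oxy)-2-methylpropanoate
Conditions: TBSCl, imidazole, DMF, 0 °C → rt
Reagents that add atoms: tert-butyldimethylsilyl chloride, CC(C)(C)[Si](C)(C)Cl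
Why: Imidazole-promoted silylation of the primary alcohol, which leaves the stereocenter untouched.

Step 2
Reactants: 2 methyl (S)-3-(TBS-oxy)-2-methylpropanoate
Product: 3 (S)-3-(TBS-oxy)-2-methylpropanal
Conditions: iBu2AlH (1.05 equiv), CH2Cl2, −78 °C; aq. NaK tartrate
Reagents that add atoms: none
Why: Partial ester reduction, in which the tetrahedral aluminium hemiacetal persists at −78 °C and releases the aldehyde only on work-up, so the α-stereocenter should not epimerise.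

Step 3
Reactants: 3 (S)-3-(TBS-oxy)-2-methylpropanal
Product: 4 (2S,3S,4S)-1-(TBS-oxy)-2,4-dimethylhex-5-en-3-ol
Conditions: (R,R)-diisopropyl tartrate (E)-crotylboronate, 4 Å sieves, toluene, −78 °C; aq. NaOH
Reagents that add atoms: (R,R)-diisopropyl tartrate (E)-crotylboronate, C/C=C/CB1O[C@@H](C(=O)OC(C)C)[C@@H](O1)C(=O)OC(C)C
Why: Roush crotylboration through a chair transition state gives the 3,4-anti relationship from the (E)-crotyl unit, and the (R,R)-reagent attacks the aldehyde face that Felkin–Anh control also favours (matched pair), which should give the 2,3-syn-3,4-anti stereotriad.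

**C1–C6 ester**

Step 4
Reactants: 4 (2S,3S,4S)-1-(TBS-oxy)-2,4-dimethylhex-5-en-3-ol
Product: 5 (2S,3S,4S)-2,4-dimethylhex-5-ene-1,3-diol
Conditions: Bu4NF, THF, 0 °C → rt
Reagents that add atoms: none
Why: Fluoride-induced cleavage of the Si–O bond of the primary silyl ether.

Step 5
Reactants: 5 (2S,3S,4S)-2,4-dimethylhex-5-ene-1,3-diol
Product: 7 (2R,3S,4S)-3-hydroxy-2,4-dimethylhex-5-enoic acid, via hydroxy aldehyde 6 (not isolated)
Conditions: TEMPO (cat.), PhI(OAc)2, MeCN/H2O, rt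
Reagents that add atoms: water, O
Why: Oxoammonium (TEMPO) oxidation is selective for the primary alcohol and carries the aldehyde hydrate on to the acid, while the secondary alcohol and the alkene should stay intact.

Step 6
Reactants: 7 (2R,3S,4S)-3-hydroxy-2,4-dimethylhex-5-enoic acid
Product: 8 methyl (2R,3S,4S)-3-hydroxy-2,4-dimethylhex-5-enoate
Conditions: Me3SiCHN2, MeOH/toluene, 0 °C
Reagents that add atoms: (trimethylsilyl)diazomethane, C[Si](C)(C)C=[N+]=[N-]
Why: Diazoalkane esterification of the acid under neutral conditions, which should not epimerise C2 or touch the β-hydroxyl.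

**Shared aldehyde**

Step 7
Reactants: 4 (2S,3S,4S)-1-(TBS-oxy)-2,4-dimethylhex-5-en-3-ol
Product: 9 (2S,3S,4S)-1,3-bis(TBS-oxy)-2,4-dimethylhex-5-ene
Conditions: TBSOTf, 2,6-lutidine, CH2Cl2, −78 → 0 °C
Reagents that add atoms: tert-butyldimethylsilyl triflate, CC(C)(C)[Si](C)(C)OS(=O)(=O)C(F)(F)F
Why: Silylation of the hindered secondary alcohol with the silyl triflate.

Step 8
Reactants: 9 (2S,3S,4S)-1,3-bis(TBS-oxy)-2,4-dimethylhex-5-ene
Product: 11 (2R,3R,4S)-3,5-bis(TBS-oxy)-2,4-dimethylpentanal, via ozonide 10 (not isolated)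
Conditions: O3, CH2Cl2, −78 °C; then PPh3, −78 °C → rt
Reagents that add atoms: ozone, [O-][O+]=O
Why: Ozonolysis of the terminal alkene with reductive work-up gives the α-methyl aldehyde under neutral conditions, which should keep the α-stereocenter.

**C7–C14 oxime (fragment B)**

Step 9
Reactants: 11 (2R,3R,4S)-3,5-bis(TBS-oxy)-2,4-dimethylpentanal
Product: 12 methyl (2Z,4S,5S,6S)-5,7-bis(TBS-oxy)-4,6-dimethylhept-2-enoate
Conditions: (CF3CH2O)2P(O)CH2CO2Me, KN(SiMe3)2, 18-crown-6, THF, −78 °C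
Reagents that add atoms: methyl bis(2,2,2-trifluoroethyl)phosphonoacetate, COC(=O)CP(=O)(OCC(F)(F)F)OCC(F)(F)F
Why: Still–Gennari olefination, in which fast elimination from the kinetic adduct of the trifluoroethyl phosphonate should give the (Z)-enoate.

Step 10
Reactants: 12 methyl (2Z,4S,5S,6S)-5,7-bis(TBS-oxy)-4,6-dimethylhept-2-enoate
Product: 13 methyl (2Z,4S,5S,6S)-5-(TBS-oxy)-7-hydroxy-4,6-dimethylhept-2-enoate
Conditions: HF·pyridine, pyridine, THF, 0 °C → rt
Reagents that add atoms: none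
Why: Buffered HF·pyridine desilylation is much faster at the primary silyl ether than at the secondary one flanked by two methyl-bearing carbons.

Step 11
Reactants: 13 methyl (2Z,4S,5S,6S)-5-(TBS-oxy)-7-hydroxy-4,6-dimethylhept-2-enoate
Product: 14 methyl (2Z,4S,5S,6R)-5-(TBS-oxy)-4,6-dimethyl-7-oxohept-2-enoate
Conditions: Dess–Martin periodinane, NaHCO3, CH2Cl2, rt
Reagents that add atoms: none
Why: Dess–Martin oxidation of the primary alcohol under buffered conditions, which should not epimerise the α-methyl aldehyde.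

Step 12
Reactants: 14 methyl (2Z,4S,5S,6R)-5-(TBS-oxy)-4,6-dimethyl-7-oxohept-2-enoate
Product: 15 methyl (2Z,4S,5S,6S,7Z)-5-(TBS-oxy)-8-iodo-4,6-dimethylnona-2,7-dienoate
Conditions: Ph3PEtI, nBuLi, THF; I2, −78 °C; NaN(SiMe3)2, −20 °C; then 14, −78 °C
Reagents that add atoms: ethyltriphenylphosphonium iodide, CC[P+](c1ccccc1)(c1ccccc1)c1ccccc1.[I-]; iodine, II
Why: Stork–Zhao-type Wittig olefination with the α-iodoethylidene ylide, which under kinetic control should place iodine cis to the chain (Z-iodoalkene) and react faster with the aldehyde than with the enoate.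

Step 13
Reactants: 15 methyl (2Z,4S,5S,6S,7Z)-5-(TBS-oxy)-8-iodo-4,6-dimethylnona-2,7-dienoate
Product: 16 (2Z,4S,5S,6S,7Z)-5-(TBS-oxy)-8-iodo-4,6-dimethylnona-2,7-dien-1-ol
Conditions: iBu2AlH (2.5 equiv), CH2Cl2, −78 °C
Reagents that add atoms: none
Why: 1,2-Reduction of the enoate by the aluminium hydride, which leaves the vinyl iodide and both alkene geometries untouched.

Step 14
Reactants: 16 (2Z,4S,5S,6S,7Z)-5-(TBS-oxy)-8-iodo-4,6-dimethylnona-2,7-dien-1-ol
Product: 17 (2Z,4S,5S,6S,7Z)-5-(TBS-oxy)-8-iodo-4,6-dimethylnona-2,7-dienal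
Conditions: Dess–Martin periodinane, pyridine, CH2Cl2, 0 °C
Reagents that add atoms: none
Why: Buffered Dess–Martin oxidation of the Z-allylic alcohol, which should give the Z-enal without isomerisation.

Step 15
Reactants: 17 (2Z,4S,5S,6S,7Z)-5-(TBS-oxy)-8-iodo-4,6-dimethylnona-2,7-dienal
Product: 18 (2Z,4S,5S,6S,7Z)-5-(TBS-oxy)-8-iodo-4,6-dimethylnona-2,7-dienal oxime
Conditions: NH2OH·HCl, pyridine, EtOH, 0 °C
Reagents that add atoms: hydroxylamine hydrochloride, NO.Cl
Why: Condensation of the aldehyde with hydroxylamine under cold buffered conditions, where 1,2-addition should outrun conjugate addition and keep the Z-alkene.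

**C15–C24 iodide (fragment A)**

Step 16
Reactants: 11 (2R,3R,4S)-3,5-bis(TBS-oxy)-2,4-dimethylpentanal
Product: 20 (2S,3S,4S,5Z)-1,3-bis(TBS-oxy)-2,4-dimethylocta-5,7-diene, via hydroxy phosphine 19 (not isolated)
Conditions: Ph2PCH2CH=CH2, tBuLi, THF, −78 °C; Ti(OiPr)4; 11; then MeI, −78 °C → rt
Reagents that add atoms: allyldiphenylphosphine, C=CCP(c1ccccc1)c1ccccc1
Why: The α-phosphinoallyl titanium reagent adds to the aldehyde to give the anti β-hydroxy phosphine, and P-methylation triggers a Horner–Wittig-type syn elimination that should give the (Z)-1,3-diene.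

Step 17
Reactants: 20 (2S,3S,4S,5Z)-1,3-bis(TBS-oxy)-2,4-dimethylocta-5,7-diene
Product: 21 (2S,3S,4S,5Z)-3-(TBS-oxy)-2,4-dimethylocta-5,7-dien-1-ol
Conditions: HF·pyridine, pyridine, THF, 0 °C → rt
Reagents that add atoms: none
Why: Selective desilylation of the primary silyl ether, as in step 10.

Step 18
Reactants: 21 (2S,3S,4S,5Z)-3-(TBS-oxy)-2,4-dimethylocta-5,7-dien-1-ol
Product: 22 (2R,3S,4S,5Z)-3-(TBS-oxy)-2,4-dimethylocta-5,7-dienal
Conditions: Dess–Martin periodinane, NaHCO3, CH2Cl2, rt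
Reagents that add atoms: none
Why: Dess–Martin oxidation of the primary alcohol, which tolerates the diene and the silyl ether.

Step 19
Reactants: 22 (2R,3S,4S,5Z)-3-(TBS-oxy)-2,4-dimethylocta-5,7-dienal; 23 (R)-4-benzyl-3-propionyloxazolidin-2-one
Product: 25 C15–C24 aldol adduct (C15 imide of the (R)-benzyl oxazolidinone; 16R-methyl; 17S-hydroxyl; 19-OTBS; 16,17-syn and 17,18-syn; Z-diene), via boron enolate 24 (not isolated)
Conditions: Bu2BOTf, Et3N, CH2Cl2, −78 → 0 °C; 22, −78 → 0 °C; pH 7 buffer, MeOH, H2O2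
Reagents that add atoms: none
Why: Evans syn-aldol, in which the (Z)-boron enolate reacts through a Zimmerman–Traxler chair and the (R)-benzyl auxiliary overrides the aldehyde bias, which should set C16 and C17 syn to each other and C17 syn to C18.

Step 20
Reactants: 25 C15–C24 aldol adduct
Product: 26 C15–C24 imide with 17,19-bis(TBS-oxy) groups
Conditions: TBSOTf, 2,6-lutidine, CH2Cl2, −78 → 0 °C
Reagents that add atoms: tert-butyldimethylsilyl triflate, CC(C)(C)[Si](C)(C)OS(=O)(=O)C(F)(F)F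
Why: Silylation of the secondary aldol hydroxyl with the silyl triflate.

Step 21
Reactants: 26 C15–C24 imide with 17,19-bis(TBS-oxy) groups
Product: 27 C15–C24 primary alcohol (15-OH; 17,19-bis-OTBS)
Conditions: LiBH4, EtOH (1 equiv), THF, 0 °C
Reagents that add atoms: none
Why: Reductive cleavage of the imide, in which borohydride attacks the exocyclic carbonyl and releases the auxiliary.

Step 22
Reactants: 27 C15–C24 primary alcohol
Product: 28 C15–C24 primary iodide (15-iodo; 17,19-bis-OTBS; Z-diene)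
Conditions: PPh3, I2, imidazole, benzene/Et2O, 0 °C, dark
Reagents that add atoms: iodine, II
Why: Appel-type iodination of the primary alcohol through its alkoxyphosphonium salt, with the iodine pre-complexed to the phosphine so the diene is not exposed to free iodine.

**Endgame**

Step 23
Reactants: 18 (2Z,4S,5S,6S,7Z)-5-(TBS-oxy)-8-iodo-4,6-dimethylnona-2,7-dienal oxime; 8 methyl (2R,3S,4S)-3-hydroxy-2,4-dimethylhex-5-enoate
Product: 32 C1–C14 (5S)-isoxazoline (4,5-dihydroisoxazole O–N=C7–C6–C5; 3-OH free; C1 methyl ester; 11-OTBS; Z-alkene at C8; Z-iodoalkene at C13), via hydroximoyl chloride 29 (not isolated), via magnesium alkoxide 30 (not isolated), via nitrile oxide 31 (not isolated)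
Conditions: 18, tBuOCl, CH2Cl2, −78 °C; separately 8 (1.5 equiv), iPrOH (3 equiv), EtMgBr (3 equiv), CH2Cl2, 0 °C; then slow addition of the chloride solution, 0 °C → rt
Reagents that add atoms: none
Why: tBuOCl chlorinates the oxime and the magnesium alkoxides dehydrochlorinate 29 to nitrile oxide 31, which adds to the terminal alkene of 30 in a concerted 1,3-dipolar (3+2) cycloaddition that forms C6–C7 and the O–C5 bond in one event. The closest known reaction type is the magnesium-alkoxide-directed nitrile oxide cycloaddition of allylic and homoallylic alcohols. The 4,5-dihydroisoxazole ring closes by a suprafacial two-bond cycloaddition, with oxygen going to the substituted alkene carbon C5 as is usual for monosubstituted alkenes. C5 is set by a chair-like chelate in which magnesium bridges the C3 alkoxide and the dipole oxygen, the C3 and C4 substituents are equatorial, and the C4 methyl lies anti to the incoming dipole with the C4 hydrogen inside, which should place the new C5–O bond syn to C3–O and anti to the C4 methyl (5S). The step needs chemoselectivity for the terminal alkene over the Z-disubstituted and iodo-trisubstituted alkenes of the dipole and suppression of dipole dimerisation; the rate gain of the magnesium alkoxide, the excess of 8 and the slow generation of 31 should secure this.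

Step 24
Reactants: 32 C1–C14 (5S)-isoxazoline
Product: 33 C1–C14 isoxazoline with 3,11-bis(TBS-oxy) groups
Conditions: TBSOTf, 2,6-lutidine, CH2Cl2, −78 → 0 °C
Reagents that add atoms: tert-butyldimethylsilyl triflate, CC(C)(C)[Si](C)(C)OS(=O)(=O)C(F)(F)F
Why: Silylation of the C3 hydroxyl, which would otherwise form a cyclic hemiketal with the C7 ketone that is unmasked later.

Step 25
Reactants: 28 C15–C24 primary iodide; 33 C1–C14 isoxazoline with 3,11-bis(TBS-oxy) groups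
Product: 36 C1–C24 isoxazoline (3,11,17,19-tetrakis-OTBS; methyl ester; Z-alkenes at C8 and C13; Z-diene), via alkyllithium 34 (not isolated), via lithium borate 35 (not isolated)
Conditions: 28 (1.5 equiv), tBuLi, Et2O, −78 °C; B-methoxy-9-BBN, THF, −78 °C → rt; then 33, Pd(dppf)Cl2 (cat.), aq. K3PO4, DMF, rt
Reagents that add atoms: none
Why: B-alkyl Suzuki–Miyaura coupling, in which the borate from iodine–lithium exchange transfers its primary alkyl group to the vinylpalladium iodide formed by oxidative addition to zerovalent palladium, with retention of the Z-olefin geometry.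

Step 26
Reactants: 36 C1–C24 isoxazoline
Product: 38 C1–C24 β-hydroxy (Z)-enone (5S-hydroxyl; C7 ketone), via hydroxy imine 37 (not isolated)
Conditions: SmI2 (2.2 equiv), THF, 0 °C; then B(OH)3, MeOH/H2O, rt
Reagents that add atoms: water, O
Why: Single-electron reduction by SmI2 cleaves the weak N–O bond of the conjugated isoxazoline, and mild hydrolysis of the imine should give the β-hydroxy enone without touching the alkenes, silyl ethers or ester.

Step 27
Reactants: 38 C1–C24 β-hydroxy (Z)-enone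
Product: 39 C1–C24 (5S,7S)-5,7-anti diol (methyl ester; 3,11,17,19-tetrakis-OTBS)
Conditions: Me4NBH(OAc)3, MeCN/AcOH, −30 °C
Reagents that add atoms: none
Why: Evans–Saksena reduction, in which the C5 hydroxyl binds the triacetoxyborohydride and delivers hydride intramolecularly through a chair transition state, which should give the 5,7-anti diol (7S).

Step 28
Reactants: 39 C1–C24 (5S,7S)-5,7-anti diol
Product: 41 CNP0103248.1, via seco methyl ester 40 (not isolated)
Conditions: 3 N aq. HCl, MeOH, rt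
Reagents that add atoms: none
Why: Acid-catalysed solvolysis removes the four silyl ethers and the δ-hydroxy ester closes to the six-membered lactone by acyl substitution at C1 by the C5 hydroxyl.

**Compound list**

1 | methyl (S)-3-hydroxy-2-methylpropanoate | COC(=O)[C@@H](C)CO | starting material
2 | methyl (S)-3-(TBS-oxy)-2-methylpropanoate | COC(=O)[C@@H](C)CO[Si](C)(C)C(C)(C)C | intermediate
3 | (S)-3-(TBS-oxy)-2-methylpropanal | O=C[C@@H](C)CO[Si](C)(C)C(C)(C)C | intermediate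
4 | (2S,3S,4S)-1-(TBS-oxy)-2,4-dimethylhex-5-en-3-ol | C=C[C@H](C)[C@H](O)[C@@H](C)CO[Si](C)(C)C(C)(C)C | intermediate
5 | (2S,3S,4S)-2,4-dimethylhex-5-ene-1,3-diol | C=C[C@H](C)[C@H](O)[C@@H](C)CO | intermediate
6 | (2R,3S,4S)-3-hydroxy-2,4-dimethylhex-5-enal (not isolated) | C=C[C@H](C)[C@H](O)[C@@H](C)C=O | intermediate
7 | (2R,3S,4S)-3-hydroxy-2,4-dimethylhex-5-enoic acid | C=C[C@H](C)[C@H](O)[C@@H](C)C(=O)O | intermediate
8 | methyl (2R,3S,4S)-3-hydroxy-2,4-dimethylhex-5-enoate | C=C[C@H](C)[C@H](O)[C@@H](C)C(=O)OC | intermediate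
9 | (2S,3S,4S)-1,3-bis(TBS-oxy)-2,4-dimethylhex-5-ene | C=C[C@H](C)[C@H](O[Si](C)(C)C(C)(C)C)[C@@H](C)CO[Si](C)(C)C(C)(C)C | intermediate
10 | secondary ozonide of 9 (1,2,4-trioxolane; new ring carbon not specified; not isolated) | C1OC(OO1)[C@H](C)[C@H](O[Si](C)(C)C(C)(C)C)[C@@H](C)CO[Si](C)(C)C(C)(C)C | intermediate
11 | (2R,3R,4S)-3,5-bis(TBS-oxy)-2,4-dimethylpentanal | O=C[C@H](C)[C@H](O[Si](C)(C)C(C)(C)C)[C@@H](C)CO[Si](C)(C)C(C)(C)C | intermediate
12 | methyl (2Z,4S,5S,6S)-5,7-bis(TBS-oxy)-4,6-dimethylhept-2-enoate | COC(=O)/C=C\[C@H](C)[C@H](O[Si](C)(C)C(C)(C)C)[C@@H](C)CO[Si](C)(C)C(C)(C)C | intermediate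
13 | methyl (2Z,4S,5S,6S)-5-(TBS-oxy)-7-hydroxy-4,6-dimethylhept-2-enoate | COC(=O)/C=C\[C@H](C)[C@H](O[Si](C)(C)C(C)(C)C)[C@@H](C)CO | intermediate
14 | methyl (2Z,4S,5S,6R)-5-(TBS-oxy)-4,6-dimethyl-7-oxohept-2-enoate | COC(=O)/C=C\[C@H](C)[C@H](O[Si](C)(C)C(C)(C)C)[C@@H](C)C=O | intermediate
15 | methyl (2Z,4S,5S,6S,7Z)-5-(TBS-oxy)-8-iodo-4,6-dimethylnona-2,7-dienoate | COC(=O)/C=C\[C@H](C)[C@H](O[Si](C)(C)C(C)(C)C)[C@@H](C)/C=C(/C)I | intermediate
16 | (2Z,4S,5S,6S,7Z)-5-(TBS-oxy)-8-iodo-4,6-dimethylnona-2,7-dien-1-ol | OC/C=C\[C@H](C)[C@H](O[Si](C)(C)C(C)(C)C)[C@@H](C)/C=C(/C)I | intermediate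
17 | (2Z,4S,5S,6S,7Z)-5-(TBS-oxy)-8-iodo-4,6-dimethylnona-2,7-dienal | O=C/C=C\[C@H](C)[C@H](O[Si](C)(C)C(C)(C)C)[C@@H](C)/C=C(/C)I | intermediate
18 | oxime of 17 (C=N isomer mixture) | ON=C/C=C\[C@H](C)[C@H](O[Si](C)(C)C(C)(C)C)[C@@H](C)/C=C(/C)I | intermediate
19 | anti β-hydroxy allyl(diphenyl)phosphine adduct of 11 (titanium alkoxide in the flask; the two new centres relative-anti and not individually specified; not isolated) | C=CC(P(c1ccccc1)c1ccccc1)C(O)[C@H](C)[C@H](O[Si](C)(C)C(C)(C)C)[C@@H](C)CO[Si](C)(C)C(C)(C)C | intermediate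
20 | (2S,3S,4S,5Z)-1,3-bis(TBS-oxy)-2,4-dimethylocta-5,7-diene | C=C/C=C\[C@H](C)[C@H](O[Si](C)(C)C(C)(C)C)[C@@H](C)CO[Si](C)(C)C(C)(C)C | intermediate
21 | (2S,3S,4S,5Z)-3-(TBS-oxy)-2,4-dimethylocta-5,7-dien-1-ol | C=C/C=C\[C@H](C)[C@H](O[Si](C)(C)C(C)(C)C)[C@@H](C)CO | intermediate
22 | (2R,3S,4S,5Z)-3-(TBS-oxy)-2,4-dimethylocta-5,7-dienal | C=C/C=C\[C@H](C)[C@H](O[Si](C)(C)C(C)(C)C)[C@@H](C)C=O | intermediate
23 | (R)-4-benzyl-3-propionyloxazolidin-2-one | CCC(=O)N1[C@H](Cc2ccccc2)COC1=O | starting material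
24 | dibutylboron (Z)-enolate of 23 (not isolated) | C/C=C(\OB(CCCC)CCCC)N1[C@H](Cc2ccccc2)COC1=O | intermediate
25 | C15–C24 aldol adduct (C15 imide; 17-OH; 19-OTBS) | C=C/C=C\[C@H](C)[C@H](O[Si](C)(C)C(C)(C)C)[C@@H](C)[C@H](O)[C@@H](C)C(=O)N1[C@H](Cc2ccccc2)COC1=O | intermediate
26 | C15–C24 imide with 17,19-bis-OTBS | C=C/C=C\[C@H](C)[C@H](O[Si](C)(C)C(C)(C)C)[C@@H](C)[C@H](O[Si](C)(C)C(C)(C)C)[C@@H](C)C(=O)N1[C@H](Cc2ccccc2)COC1=O | intermediate
27 | C15–C24 primary alcohol (15-OH; 17,19-bis-OTBS) | C=C/C=C\[C@H](C)[C@H](O[Si](C)(C)C(C)(C)C)[C@@H](C)[C@H](O[Si](C)(C)C(C)(C)C)[C@@H](C)CO | intermediate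
28 | C15–C24 primary iodide (17,19-bis-OTBS) | C=C/C=C\[C@H](C)[C@H](O[Si](C)(C)C(C)(C)C)[C@@H](C)[C@H](O[Si](C)(C)C(C)(C)C)[C@@H](C)CI | intermediate
29 | hydroximoyl chloride of 18 (not isolated) | ON=C(Cl)/C=C\[C@H](C)[C@H](O[Si](C)(C)C(C)(C)C)[C@@H](C)/C=C(/C)I | intermediate
30 | bromomagnesium alkoxide of 8 (not isolated) | C=C[C@H](C)[C@H](O[Mg]Br)[C@@H](C)C(=O)OC | intermediate
31 | C7–C14 nitrile oxide (not isolated) | [O-][N+]#C/C=C\[C@H](C)[C@H](O[Si](C)(C)C(C)(C)C)[C@@H](C)/C=C(/C)I | intermediate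
32 | C1–C14 (5S)-isoxazoline (3-OH; 11-OTBS; methyl ester; vinyl iodide) | I/C(C)=C\[C@H](C)[C@@H](O[Si](C)(C)C(C)(C)C)[C@@H](C)/C=C\C1=NO[C@@H](C1)[C@H](C)[C@H](O)[C@@H](C)C(=O)OC | intermediate
33 | C1–C14 isoxazoline with 3,11-bis-OTBS | I/C(C)=C\[C@H](C)[C@@H](O[Si](C)(C)C(C)(C)C)[C@@H](C)/C=C\C1=NO[C@@H](C1)[C@H](C)[C@H](O[Si](C)(C)C(C)(C)C)[C@@H](C)C(=O)OC | intermediate
34 | C15–C24 alkyllithium (not isolated) | C=C/C=C\[C@H](C)[C@H](O[Si](C)(C)C(C)(C)C)[C@@H](C)[C@H](O[Si](C)(C)C(C)(C)C)[C@@H](C)C[Li] | intermediate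
35 | lithium B-alkyl-B-methoxy-9-BBN borate (not isolated) | C=C/C=C\[C@H](C)[C@H](O[Si](C)(C)C(C)(C)C)[C@@H](C)[C@H](O[Si](C)(C)C(C)(C)C)[C@@H](C)C[B-]1(OC)C2CCCC1CCC2.[Li+] | intermediate
36 | C1–C24 isoxazoline (3,11,17,19-tetrakis-OTBS; methyl ester) | C=C/C=C\[C@H](C)[C@H](O[Si](C)(C)C(C)(C)C)[C@@H](C)[C@H](O[Si](C)(C)C(C)(C)C)[C@@H](C)C/C(C)=C\[C@H](C)[C@@H](O[Si](C)(C)C(C)(C)C)[C@@H](C)/C=C\C1=NO[C@@H](C1)[C@H](C)[C@H](O[Si](C)(C)C(C)(C)C)[C@@H](C)C(=O)OC | intermediate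
37 | C1–C24 β-hydroxy N–H ketimine (not isolated) | C=C/C=C\[C@H](C)[C@H](O[Si](C)(C)C(C)(C)C)[C@@H](C)[C@H](O[Si](C)(C)C(C)(C)C)[C@@H](C)C/C(C)=C\[C@H](C)[C@@H](O[Si](C)(C)C(C)(C)C)[C@@H](C)/C=C\C(=N)C[C@H](O)[C@H](C)[C@H](O[Si](C)(C)C(C)(C)C)[C@@H](C)C(=O)OC | intermediate
38 | C1–C24 β-hydroxy (Z)-enone (5S-OH; C7 ketone) | C=C/C=C\[C@H](C)[C@H](O[Si](C)(C)C(C)(C)C)[C@@H](C)[C@H](O[Si](C)(C)C(C)(C)C)[C@@H](C)C/C(C)=C\[C@H](C)[C@@H](O[Si](C)(C)C(C)(C)C)[C@@H](C)/C=C\C(=O)C[C@H](O)[C@H](C)[C@H](O[Si](C)(C)C(C)(C)C)[C@@H](C)C(=O)OC | intermediate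
39 | C1–C24 (5S,7S)-anti diol (methyl ester; 3,11,17,19-tetrakis-OTBS) | C=C/C=C\[C@H](C)[C@H](O[Si](C)(C)C(C)(C)C)[C@@H](C)[C@H](O[Si](C)(C)C(C)(C)C)[C@@H](C)C/C(C)=C\[C@H](C)[C@@H](O[Si](C)(C)C(C)(C)C)[C@@H](C)/C=C\[C@@H](O)C[C@H](O)[C@H](C)[C@H](O[Si](C)(C)C(C)(C)C)[C@@H](C)C(=O)OC | intermediate
40 | seco methyl ester hexaol (not isolated) | C=C/C=C\[C@H](C)[C@H](O)[C@@H](C)[C@H](O)[C@@H](C)C/C(C)=C\[C@H](C)[C@@H](O)[C@@H](C)/C=C\[C@@H](O)C[C@H](O)[C@H](C)[C@H](O)[C@@H](C)C(=O)OC | intermediate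
41 | CNP0103248.1 | C=C/C=C\[C@H](C)[C@H](O)[C@@H](C)[C@H](O)[C@@H](C)C/C(C)=C\[C@H](C)[C@@H](O)[C@@H](C)/C=C\[C@@H](O)C[C@@H]1OC(=O)[C@H](C)[C@@H](O)[C@H]1C | target

**Totals**

Total step count: 28.
Longest linear sequence: 18 steps (steps 1–3, 7–15, 23–28, from 1).

**Steps most likely to fail**

Step 23. The cycloaddition may suffer from weak facial direction by the homoallylic magnesium alkoxide, from dimerisation of the dipole, or from capture of the dipole by its own iodoalkene. The fallback sets out from 8 and 17 and comes back at 39; it sets the C5 oxygen by directed ketone reduction and not by cycloaddition. 8 would be silylated (TBSOTf, 2,6-lutidine) to methyl (2R,3S,4S)-3-(TBS-oxy)-2,4-dimethylhex-5-enoate F1. Wacker oxidation (PdCl2, CuCl, O2, DMF/H2O) would give methyl (2R,3S,4R)-3-(TBS-oxy)-2,4-dimethyl-5-oxohexanoate F2. Its boron enolate (Ipc2BCl of the handedness matched to the 7S carbinol, Et3N) would add to enal 17 to give the C1–C14 7-hydroxy-5-ketone F3. Me4NBH(OAc)3 would reduce the C5 ketone under direction of the C7 hydroxyl to the C1–C14 5,7-anti diol iodide F4. B-alkyl Suzuki coupling of F4 with borate 35 under the conditions of step 25 would give 39.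

Step 26. The single-electron N–O cleavage may isomerise the Z-alkene at the radical-anion or imine stage, over-reduce the enone, or stall at imine hydrolysis on the large diene-bearing substrate. The fallback sets out from 33 and comes back at 39; it moves the unmasking before the cross-coupling and uses a non-radical cleavage. Mo(CO)6 in MeCN/H2O would open 33 to the C1–C14 β-hydroxy (Z)-enone iodide F5. Me4NBH(OAc)3 would reduce F5 to the anti diol iodide F4 described above, and Suzuki coupling with 35 would give 39.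

Step 25. Transmetalation may be slow against protodeboronation of the hindered β-branched alkyl group, or palladium may attack the N–O bond of the isoxazoline. The fallback sets out from 15 and 35 and comes back at 36; it runs the coupling earlier on the simpler ester and the cycloaddition last. Coupling of 35 with 15 (Pd(dppf)Cl2, aq. K3PO4, DMF) would give the C7–C24 (Z)-enoate F6. iBu2AlH would give the allylic alcohol F7, Dess–Martin oxidation the enal F8, and NH2OH·HCl/pyridine the oxime F9. tBuOCl would give the hydroximoyl chloride F10, and addition to magnesium alkoxide 30 would pass through the nitrile oxide F11 to the C1–C24 isoxazoline with free 3-OH F12. TBSOTf/2,6-lutidine would convert F12 into 36.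

**Further compounds**

F1 | step 23 | methyl (2R,3S,4S)-3-(TBS-oxy)-2,4-dimethylhex-5-enoate | C=C[C@H](C)[C@H](O[Si](C)(C)C(C)(C)C)[C@@H](C)C(=O)OC
F2 | step 23 | methyl (2R,3S,4R)-3-(TBS-oxy)-2,4-dimethyl-5-oxohexanoate | CC(=O)[C@H](C)[C@H](O[Si](C)(C)C(C)(C)C)[C@@H](C)C(=O)OC
F3 | step 23 | C1–C14 (7S)-7-hydroxy-5-ketone (3,11-bis-OTBS; methyl ester; vinyl iodide) | I/C(C)=C\[C@H](C)[C@@H](O[Si](C)(C)C(C)(C)C)[C@@H](C)/C=C\[C@@H](O)CC(=O)[C@H](C)[C@H](O[Si](C)(C)C(C)(C)C)[C@@H](C)C(=O)OC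
F4 | step 23 | C1–C14 (5S,7S)-anti diol iodide (3,11-bis-OTBS; methyl ester) | I/C(C)=C\[C@H](C)[C@@H](O[Si](C)(C)C(C)(C)C)[C@@H](C)/C=C\[C@@H](O)C[C@H](O)[C@H](C)[C@H](O[Si](C)(C)C(C)(C)C)[C@@H](C)C(=O)OC
F5 | step 26 | C1–C14 β-hydroxy (Z)-enone iodide (5S-OH; C7 ketone; 3,11-bis-OTBS) | I/C(C)=C\[C@H](C)[C@@H](O[Si](C)(C)C(C)(C)C)[C@@H](C)/C=C\C(=O)C[C@H](O)[C@H](C)[C@H](O[Si](C)(C)C(C)(C)C)[C@@H](C)C(=O)OC
F6 | step 25 | C7–C24 methyl (Z)-enoate (11,17,19-tris-OTBS) | C=C/C=C\[C@H](C)[C@H](O[Si](C)(C)C(C)(C)C)[C@@H](C)[C@H](O[Si](C)(C)C(C)(C)C)[C@@H](C)C/C(C)=C\[C@H](C)[C@@H](O[Si](C)(C)C(C)(C)C)[C@@H](C)/C=C\C(=O)OC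
F7 | step 25 | C7–C24 (Z)-allylic alcohol | C=C/C=C\[C@H](C)[C@H](O[Si](C)(C)C(C)(C)C)[C@@H](C)[C@H](O[Si](C)(C)C(C)(C)C)[C@@H](C)C/C(C)=C\[C@H](C)[C@@H](O[Si](C)(C)C(C)(C)C)[C@@H](C)/C=C\CO
F8 | step 25 | C7–C24 (Z)-enal | C=C/C=C\[C@H](C)[C@H](O[Si](C)(C)C(C)(C)C)[C@@H](C)[C@H](O[Si](C)(C)C(C)(C)C)[C@@H](C)C/C(C)=C\[C@H](C)[C@@H](O[Si](C)(C)C(C)(C)C)[C@@H](C)/C=C\C=O
F9 | step 25 | C7–C24 (Z)-enal oxime | C=C/C=C\[C@H](C)[C@H](O[Si](C)(C)C(C)(C)C)[C@@H](C)[C@H](O[Si](C)(C)C(C)(C)C)[C@@H](C)C/C(C)=C\[C@H](C)[C@@H](O[Si](C)(C)C(C)(C)C)[C@@H](C)/C=C\C=NO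
F10 | step 25 | C7–C24 hydroximoyl chloride | C=C/C=C\[C@H](C)[C@H](O[Si](C)(C)C(C)(C)C)[C@@H](C)[C@H](O[Si](C)(C)C(C)(C)C)[C@@H](C)C/C(C)=C\[C@H](C)[C@@H](O[Si](C)(C)C(C)(C)C)[C@@H](C)/C=C\C(Cl)=NO
F11 | step 25 | C7–C24 nitrile oxide | C=C/C=C\[C@H](C)[C@H](O[Si](C)(C)C(C)(C)C)[C@@H](C)[C@H](O[Si](C)(C)C(C)(C)C)[C@@H](C)C/C(C)=C\[C@H](C)[C@@H](O[Si](C)(C)C(C)(C)C)[C@@H](C)/C=C\C#[N+][O-]
F12 | step 25 | C1–C24 isoxazoline with free 3-OH | C=C/C=C\[C@H](C)[C@H](O[Si](C)(C)C(C)(C)C)[C@@H](C)[C@H](O[Si](C)(C)C(C)(C)C)[C@@H](C)C/C(C)=C\[C@H](C)[C@@H](O[Si](C)(C)C(C)(C)C)[C@@H](C)/C=C\C1=NO[C@@H](C1)[C@H](C)[C@H](O)[C@@H](C)C(=O)OC
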